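**Assumption:** the target SMILES has no stereocentre or stereoaxis, so the molecule is achiral; "single enantiomer" is read as the single constitutional isomer shown, and no stereocontrol is needed.

## Retrosynthetic overview

1. Target 7 ← removal of two pivalate esters from 6.
2. C5–OH of 6 ← chromone-carbonyl-directed C–H hydroxylation of 5 (the A-ring oxygenation is completed last).
3. Pyranone ring of 5 (O1–C8a bond) ← proposed photoredox dehydrogenative C–H/enol O–H annulation of 1,3-diketone 4. This is the only ring formed; the A and B rings are purchased.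
4. Diketone 4 ← C-acylation of ketone 2 with 3,4,5-trimethoxybenzoyl chloride 3; 2 ← pivaloylation of 3',4'-dihydroxyacetophenone 1.

Both ortho C–H bonds of the 3,4,5-trimethoxybenzoyl unit are oxygenated in turn: one becomes O1 (step 3), the other the 5-OH (step 4).

## Route

**Step 1**
Reactants: 1, 1-(3,4-dihydroxyphenyl)ethan-1-one (3',4'-dihydroxyacetophenone)
Product: 2, 4-acetyl-1,2-phenylene bis(2,2-dimethylpropanoate) (3',4'-bis(pivaloyloxy)acetophenone)
Conditions: PivCl (2.4 equiv), Et3N, DMAP (cat.), CH2Cl2, 0 °C → rt
Reagents that add atoms: pivaloyl chloride, CC(C)(C)C(=O)Cl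
Why: DMAP-catalysed O-acylation of both phenols; the pivalates make the B-ring electron-poor, which is needed for site selectivity in step 3 and oxidant tolerance in step 4.

**Step 2**
Reactants: 2, 4-acetyl-1,2-phenylene bis(2,2-dimethylpropanoate); 3, 3,4,5-trimethoxybenzoyl chloride
Product: 4, 4-[3-oxo-3-(3,4,5-trimethoxyphenyl)propanoyl]-1,2-phenylene bis(2,2-dimethylpropanoate) (a 1,3-diaryl-1,3-diketone, present mainly as the chelated enol)
Conditions: MgBr2·OEt2 (2.5 equiv), i-Pr2NEt (3 equiv), CH2Cl2, rt; then 1 M HCl
Reagents that add atoms: none (all new atoms come from 3)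
Why: Soft-enolisation crossed-Claisen C-acylation; the magnesium enolate formed with an amine base is acylated at carbon by the acid chloride and the product is held as a Mg diketonate, while the hindered aryl pivalates survive the non-nucleophilic base.

**Step 3**
Reactants: 4, the 1,3-diketone from step 2
Product: 5, 4-(6,7,8-trimethoxy-4-oxo-4H-chromen-2-yl)-1,2-phenylene bis(2,2-dimethylpropanoate) (3',4'-bis(pivaloyloxy)-6,7,8-trimethoxyflavone)
Conditions: 9-mesityl-3,6-di-tert-butyl-10-phenylacridinium BF4 (5 mol%), Co(dmgH)2(py)Cl (5 mol%), DCE/HFIP (3:1), 450 nm LEDs, Ar, 25 °C (–H2)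
Reagents that add atoms: none
Why: Proposed new method: acceptorless photoredox/cobaloxime dehydrogenative C(sp2)–H/enol O–H annulation. The excited acridinium (E* ≈ +2.0 V vs SCE) oxidises only the 3,4,5-trimethoxyaryl ketone ring (estimated ≈ +1.6–1.7 V; the bis-pivaloyloxy ring, estimated > +2.2 V, cannot compete as the annulation site). The radical cation carries its charge at the two equivalent ortho carbons (each para to an OMe), and the enol oxygen on the distal carbonyl carbon adds there through a six-membered transition state. Proton loss and Co(II)-mediated H-atom removal (Co(III)–H + H+ → H2) rearomatise to the chromone, and the acridine radical returns Co(III) to Co(II). Oxygen-free conditions avoid α-peroxidation of the diketone. The closest known reaction types are acridinium/cobaloxime dehydrogenative arene C–H amination/etherification and photoredox C–H lactonisation of 2-arylbenzoic acids (arene radical cations trapped by N/O nucleophiles); the same O1–C8a bond is made conventionally by Cu-catalysed O-arylation of 1-(2-haloaryl)-1,3-diketones. A 1,3-diketone enol closing a 4-pyranone at an unfunctionalised aryl C–H has not been shown.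

**Step 4**
Reactants: 5, 3',4'-bis(pivaloyloxy)-6,7,8-trimethoxyflavone
Product: 6, 4-(5-hydroxy-6,7,8-trimethoxy-4-oxo-4H-chromen-2-yl)-1,2-phenylene bis(2,2-dimethylpropanoate)
Conditions: [RuCl2(p-cymene)]2 (5 mol%), PhI(OCOCF3)2 (2 equiv), TFA/TFAA (1:1), 80 °C; then aq. NaHCO3/THF
Reagents that add atoms: [bis(trifluoroacetoxy)iodo]benzene, O=C(OI(OC(=O)C(F)(F)F)c1ccccc1)C(F)(F)F (the C5 oxygen arrives as a trifluoroacetate, hydrolysed on workup)
Why: Known Ru(II)-catalysed carbonyl-directed ortho-C–H hydroxylation, demonstrated on flavones and chromones; carboxylate-assisted ruthenation through a five-membered ruthenacycle on the C4 carbonyl can only occur at C5 (the sole A-ring C–H), and the product stays masked as the trifluoroacetate until workup, protecting the 5-hydroxy-8-methoxy ring from over-oxidation.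

**Step 5**
Reactants: 6, the 5-hydroxyflavone bis-pivalate from step 4
Product: 7, sideritiflavone, 2-(3,4-dihydroxyphenyl)-5-hydroxy-6,7,8-trimethoxy-4H-chromen-4-one
Conditions: K2CO3 (3 equiv), degassed MeOH/THF, rt, Ar; then 1 M HCl
Reagents that add atoms: none
Why: Base-mediated methanolysis (transesterification) of the two aryl pivalates; aryl methyl ethers, the chelated 5-OH and the flavone core are inert at rt, and working under argon with an acidic quench prevents catechol autoxidation.

## Compound list

1 | 1-(3,4-dihydroxyphenyl)ethan-1-one | CC(=O)c1ccc(O)c(O)c1 | starting material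
2 | 4-acetyl-1,2-phenylene bis(2,2-dimethylpropanoate) | CC(=O)c1ccc(OC(=O)C(C)(C)C)c(OC(=O)C(C)(C)C)c1 | intermediate
3 | 3,4,5-trimethoxybenzoyl chloride | COc1cc(C(=O)Cl)cc(OC)c1OC | starting material
4 | 4-[3-oxo-3-(3,4,5-trimethoxyphenyl)propanoyl]-1,2-phenylene bis(2,2-dimethylpropanoate) | COc1cc(C(=O)CC(=O)c2ccc(OC(=O)C(C)(C)C)c(OC(=O)C(C)(C)C)c2)cc(OC)c1OC | intermediate
5 | 4-(6,7,8-trimethoxy-4-oxo-4H-chromen-2-yl)-1,2-phenylene bis(2,2-dimethylpropanoate) | COc1c(OC)cc2c(=O)cc(-c3ccc(OC(=O)C(C)(C)C)c(OC(=O)C(C)(C)C)c3)oc2c1OC | intermediate
6 | 4-(5-hydroxy-6,7,8-trimethoxy-4-oxo-4H-chromen-2-yl)-1,2-phenylene bis(2,2-dimethylpropanoate) | COc1c(OC)c(O)c2c(=O)cc(-c3ccc(OC(=O)C(C)(C)C)c(OC(=O)C(C)(C)C)c3)oc2c1OC | intermediate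
7 | sideritiflavone, 2-(3,4-dihydroxyphenyl)-5-hydroxy-6,7,8-trimethoxy-4H-chromen-4-one | COc1c(OC)c(O)c2c(=O)cc(-c3ccc(O)c(O)c3)oc2c1OC | target

## Summary

Total step count: 5
Longest linear sequence: 5 steps (1 → 2 → 4 → 5 → 6 → 7; 3 is a purchased coupling partner)

**Three steps most likely to fail**

- **Step 3 (proposed new annulation).** Risks: the enol is oxidised instead of the arene (diketonyl radical dimerisation), or the cobalt cycle fails to turn over. Fallback (known chemistry): replace 3 with 2-bromo-3,4,5-trimethoxybenzoyl chloride (from 2-bromo-3,4,5-trimethoxybenzoic acid and (COCl)2), carry out the same step 2 acylation, then close the ring by Cu-catalysed intramolecular Ullmann O-arylation of the enol (CuI/1,10-phenanthroline, K3PO4, toluene or DMF, 100 °C). This gives the same flavone 5 and the route continues unchanged.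

- **Step 4 (C5–H hydroxylation).** Risks: slow ruthenation at a C–H flanked by the 6-OMe, or oxidative demethylation to the 5,8-quinone if the product is not kept as its trifluoroacetate. Fallback: drop late-stage C–H oxidation and bring the C5 oxygen in with the A-ring. Start from 1-(2-hydroxy-3,4,5,6-tetramethoxyphenyl)ethanone, acylate with 3,4-bis(benzyloxy)benzoyl chloride, run Baker–Venkataraman rearrangement and acid cyclodehydration to the 5,6,7,8-tetramethoxyflavone, then use BCl3 to cleave the chelated 5-OMe and both benzyl ethers.

- **Step 2 (soft-enolisation C-acylation).** Risks: O-acylation, double acylation, or acyl transfer from the aryl pivalates. Fallback: use hard enolate chemistry with a protecting-group relay. Treat 3',4'-bis(benzyloxy)acetophenone with LiHMDS (2.2 equiv, THF, –78 °C) and 3 to give the dibenzyl diketone, hydrogenolyse (H2, Pd/C), and pivaloylate the catechol (PivCl, Et3N; phenols react much faster than the chelated enol) to rejoin the route at 4.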